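**Retrosynthetic overview**
1. Target 14 ⇒ oxidation of C1 carbinol 13; the oxirane ⇒ hydroxyl-directed epoxidation of cis-allylic alcohol 12, obtained by Luche reduction of 6-acyloxy enone 11.
2. C6–O ⇒ enolate hydroxylation anti to the C5 side chain, then senecioylation; C8 angelate ⇒ mixed-anhydride esterification.
3. Prenyl terminus ⇒ cross-metathesis of an allyl carbinol with 2-methyl-2-butene; C8 stereocentre and C8–C9 bond ⇒ Brown allylation of an enal.
4. Enal ⇒ allylic oxidation of the isopropenyl methyl of (R)-(−)-carvone, which supplies the carbocycle and C5.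
5. Ring order: the six-membered ring is bought in; the oxirane is the only ring made (step 8).

Assumption: (R)-(−)-carvone is the only numbered starting material; all other commercial inputs are treated as reagents and are given with SMILES where their atoms enter. Ring positions use carvone numbering (C1 carbonyl, C2 methyl-bearing carbon, C5 side-chain carbon, C6 oxygenated carbon); the side-chain carbinol carbon is C8.

**Step 1**
Reactants: 1 (R)-(−)-carvone
Product: 3 2-[(1R)-4-methyl-5-oxocyclohex-3-en-1-yl]prop-2-enal, via 10-hydroxycarvone 2 (not isolated)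
Conditions: SeO2 (0.3 equiv), t-BuOOH (2.5 equiv), salicylic acid (0.1 equiv), CH2Cl2, rt, 36 h; aq Na2S2O3 wash; crude CH2Cl2 solution, activated MnO2 (15 equiv), rt, 4 h
Reagents that add atoms: tert-butyl hydroperoxide CC(C)(C)OO (oxygen source), relayed through selenium dioxide O=[Se]=O
Why: SeO2 allylic oxidation (ene reaction then [2,3]-shift) attacks only the electron-rich 1,1-disubstituted alkene at its methyl group, the deactivated enone alkene is spared, MnO2 converges alcohol 2 to the enal, and C5 is untouched.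

**Step 2**
Reactants: 3 2-[(1R)-4-methyl-5-oxocyclohex-3-en-1-yl]prop-2-enal
Product: 5 (5R)-5-[(3S)-3-hydroxyhexa-1,5-dien-2-yl]-2-methylcyclohex-2-en-1-one, via diisopinocampheylborinate ester 4 (not isolated)
Conditions: (−)-Ipc2BOMe (1.3 equiv), allylmagnesium bromide (1.2 equiv), Et2O, 0 °C to rt, 1 h; then 3, −78 °C, 2 h; HOCH2CH2NH2, rt
Reagents that add atoms: allylmagnesium bromide C=CC[Mg]Br, transferred as (−)-B-allyldiisopinocampheylborane C=CCB([C@@H]1C[C@@H]2C[C@H]([C@H]1C)C2(C)C)[C@@H]1C[C@@H]2C[C@H]([C@H]1C)C2(C)C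
Why: Brown allylboration through a chair six-membered transition state, in which the Ipc groups from (+)-α-pinene deliver allyl to the aldehyde face that gives 8S (same sense as benzaldehyde), the aldehyde reacts far faster than the enone ketone, and the non-oxidative work-up avoids peroxide epoxidation of the enone.

**Step 3**
Reactants: 5 (5R)-5-[(3S)-3-hydroxyhexa-1,5-dien-2-yl]-2-methylcyclohex-2-en-1-one
Product: 6 (5R)-5-[(3S)-3-hydroxy-6-methylhepta-1,5-dien-2-yl]-2-methylcyclohex-2-en-1-one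
Conditions: 2-methyl-2-butene (excess, co-solvent), second-generation Grubbs catalyst (H2IMes)(PCy3)Cl2Ru=CHPh (5 mol %), CH2Cl2, 40 °C, sealed tube, 12 h
Reagents that add atoms: 2-methyl-2-butene CC=C(C)C
Why: Olefin cross-metathesis engages only the monosubstituted terminal alkene (the 1,1-disubstituted and enone alkenes are inert), converting allyl into prenyl without touching a stereocentre.

**Step 4**
Reactants: 6 (5R)-5-[(3S)-3-hydroxy-6-methylhepta-1,5-dien-2-yl]-2-methylcyclohex-2-en-1-one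
Product: 7 (3S)-6-methyl-2-[(1R)-4-methyl-5-oxocyclohex-3-en-1-yl]hepta-1,5-dien-3-yl (2Z)-2-methylbut-2-enoate
Conditions: angelic acid (3 equiv), 2,4,6-trichlorobenzoyl chloride (3 equiv), Et3N (3 equiv), toluene, rt, 2 h; then 6, 80 °C, 12 h, no DMAP
Reagents that add atoms: angelic acid C/C=C(/C)C(=O)O
Why: Yamaguchi-type mixed-anhydride esterification run without DMAP acylates the secondary allylic alcohol with retention at C8 and without Z-to-E isomerisation of the angelate.

**Step 5**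
Reactants: 7 (3S)-6-methyl-2-[(1R)-4-methyl-5-oxocyclohex-3-en-1-yl]hepta-1,5-dien-3-yl (2Z)-2-methylbut-2-enoate
Product: 10 (3S)-2-[(1S,2S)-2-hydroxy-4-methyl-3-oxocyclohex-4-en-1-yl]-6-methylhepta-1,5-dien-3-yl (2Z)-2-methylbut-2-enoate, via sodium dienolate 8 (not isolated), via sodium alkoxide 9 (not isolated)
Conditions: NaN(SiMe3)2 (1.1 equiv), THF, −78 °C, 30 min; (±)-trans-2-(phenylsulfonyl)-3-phenyloxaziridine (1.4 equiv), −78 °C, 1 h; sat. aq NH4Cl, −78 °C
Reagents that add atoms: 2-(phenylsulfonyl)-3-phenyloxaziridine (Davis oxaziridine) O=S(=O)(N1OC1c1ccccc1)c1ccccc1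
Why: Kinetic deprotonation at C6 gives the cross-conjugated dienolate and Davis enolate hydroxylation delivers oxygen to the face opposite the bulky C5 side chain, setting the C6 hydroxyl trans to it (the angelate has no α-hydrogen and the alkenes are inert to the oxaziridine).

**Step 6**
Reactants: 10 (3S)-2-[(1S,2S)-2-hydroxy-4-methyl-3-oxocyclohex-4-en-1-yl]-6-methylhepta-1,5-dien-3-yl (2Z)-2-methylbut-2-enoate
Product: 11 (3S)-6-methyl-2-[(1S,2S)-4-methyl-2-[(3-methylbut-2-enoyl)oxy]-3-oxocyclohex-4-en-1-yl]hepta-1,5-dien-3-yl (2Z)-2-methylbut-2-enoate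
Conditions: 3-methylbut-2-enoyl chloride (1.5 equiv), pyridine (3 equiv), DMAP (0.1 equiv), CH2Cl2, 0 °C, 2 h
Reagents that add atoms: 3-methylbut-2-enoyl chloride CC(C)=CC(=O)Cl
Why: O-acylation with an acid chloride under weak-base catalysis proceeds with retention at C6, and cold pyridine avoids both the vinylketene (deconjugation) pathway and C6 epimerisation.

**Step 7**
Reactants: 11 (3S)-6-methyl-2-[(1S,2S)-4-methyl-2-[(3-methylbut-2-enoyl)oxy]-3-oxocyclohex-4-en-1-yl]hepta-1,5-dien-3-yl (2Z)-2-methylbut-2-enoate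
Product: 12 (3S)-2-[(1S,2S,3S)-3-hydroxy-4-methyl-2-[(3-methylbut-2-enoyl)oxy]cyclohex-4-en-1-yl]-6-methylhepta-1,5-dien-3-yl (2Z)-2-methylbut-2-enoate
Conditions: NaBH4 (1.1 equiv), CeCl3·7H2O (1.2 equiv), MeOH, −78 °C, 1 h
Reagents that add atoms: none
Why: Luche 1,2-reduction with axial hydride delivery to the half-chair bearing equatorial C5 and C6 substituents gives the equatorial C1 hydroxyl, cis to the side chain and trans to the senecioate (as carvone gives cis-carveol), while both esters survive.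

**Step 8**
Reactants: 12 (3S)-2-[(1S,2S,3S)-3-hydroxy-4-methyl-2-[(3-methylbut-2-enoyl)oxy]cyclohex-4-en-1-yl]-6-methylhepta-1,5-dien-3-yl (2Z)-2-methylbut-2-enoate
Product: 13 (3S)-2-[(1S,3S,4S,5R,6R)-5-hydroxy-6-methyl-4-[(3-methylbut-2-enoyl)oxy]-7-oxabicyclo[4.1.0]heptan-3-yl]-6-methylhepta-1,5-dien-3-yl (2Z)-2-methylbut-2-enoate
Conditions: VO(acac)2 (5 mol %), t-BuOOH (5.5 M in decane, 1.5 equiv), CH2Cl2, 0 °C to rt
Reagents that add atoms: tert-butyl hydroperoxide CC(C)(C)OO
Why: Hydroxyl-directed epoxidation through a vanadium alkoxide–peroxide complex delivers oxygen to the ring alkene on the face of the C1 hydroxyl (cis to the side chain, trans to the senecioate), and the side-chain alkenes, which have no free hydroxyl, do not react.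

**Step 9**
Reactants: 13 (3S)-2-[(1S,3S,4S,5R,6R)-5-hydroxy-6-methyl-4-[(3-methylbut-2-enoyl)oxy]-7-oxabicyclo[4.1.0]heptan-3-yl]-6-methylhepta-1,5-dien-3-yl (2Z)-2-methylbut-2-enoate
Product: 14 (3S)-6-methyl-2-[(1S,3S,4S,6S)-6-methyl-4-[(3-methylbut-2-enoyl)oxy]-5-oxo-7-oxabicyclo[4.1.0]heptan-3-yl]hepta-1,5-dien-3-yl (2Z)-2-methylbut-2-enoate
Conditions: Dess–Martin periodinane (1.5 equiv), NaHCO3 (5 equiv), CH2Cl2, 0 °C to rt
Reagents that add atoms: none
Why: Buffered Dess–Martin oxidation converts the C1 carbinol to the ketone under near-neutral conditions, so the epoxide, both unsaturated esters and the epimerisable C6 centre are preserved.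

**Compound list**
1 | (R)-(−)-carvone, (5R)-2-methyl-5-(prop-1-en-2-yl)cyclohex-2-en-1-one | C=C(C)[C@@H]1CC=C(C)C(=O)C1 | starting material
2 | (5R)-5-(3-hydroxyprop-1-en-2-yl)-2-methylcyclohex-2-en-1-one (10-hydroxycarvone) | C=C(CO)[C@@H]1CC=C(C)C(=O)C1 | intermediate (not isolated)
3 | 2-[(1R)-4-methyl-5-oxocyclohex-3-en-1-yl]prop-2-enal | C=C(C=O)[C@@H]1CC=C(C)C(=O)C1 | intermediate
4 | (3S)-2-[(1R)-4-methyl-5-oxocyclohex-3-en-1-yl]hexa-1,5-dien-3-yl diisopinocampheylborinate (Ipc groups from (+)-α-pinene) | C=C([C@H](CC=C)OB([C@@H]2C[C@@H]3C[C@H]([C@H]2C)C3(C)C)[C@@H]2C[C@@H]3C[C@H]([C@H]2C)C3(C)C)[C@@H]1CC=C(C)C(=O)C1 | intermediate (not isolated)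
5 | (5R)-5-[(3S)-3-hydroxyhexa-1,5-dien-2-yl]-2-methylcyclohex-2-en-1-one | C=C([C@H](CC=C)O)[C@@H]1CC=C(C)C(=O)C1 | intermediate
6 | (5R)-5-[(3S)-3-hydroxy-6-methylhepta-1,5-dien-2-yl]-2-methylcyclohex-2-en-1-one | C=C([C@H](CC=C(C)C)O)[C@@H]1CC=C(C)C(=O)C1 | intermediate
7 | (3S)-6-methyl-2-[(1R)-4-methyl-5-oxocyclohex-3-en-1-yl]hepta-1,5-dien-3-yl (2Z)-2-methylbut-2-enoate | C=C([C@H](CC=C(C)C)OC(=O)/C(C)=C\C)[C@@H]1CC=C(C)C(=O)C1 | intermediate
8 | sodium cross-conjugated dienolate of 7 (C1–O⁻, C1=C6) | C=C([C@H](CC=C(C)C)OC(=O)/C(C)=C\C)[C@@H]1CC=C(C)C([O-])=C1.[Na+] | intermediate (not isolated)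
9 | sodium alkoxide of 10 (C6–O⁻ trans to the side chain) | C=C([C@H](CC=C(C)C)OC(=O)/C(C)=C\C)[C@@H]1CC=C(C)C(=O)[C@H]1[O-].[Na+] | intermediate (not isolated)
10 | (3S)-2-[(1S,2S)-2-hydroxy-4-methyl-3-oxocyclohex-4-en-1-yl]-6-methylhepta-1,5-dien-3-yl (2Z)-2-methylbut-2-enoate (C6-OH trans to side chain; the ring descriptor at C5 changes from R to S by priority only) | C=C([C@H](CC=C(C)C)OC(=O)/C(C)=C\C)[C@@H]1CC=C(C)C(=O)[C@H]1O | intermediate
11 | (3S)-6-methyl-2-[(1S,2S)-4-methyl-2-[(3-methylbut-2-enoyl)oxy]-3-oxocyclohex-4-en-1-yl]hepta-1,5-dien-3-yl (2Z)-2-methylbut-2-enoate | C=C([C@H](CC=C(C)C)OC(=O)/C(C)=C\C)[C@@H]1CC=C(C)C(=O)[C@H]1OC(=O)C=C(C)C | intermediate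
12 | (3S)-2-[(1S,2S,3S)-3-hydroxy-4-methyl-2-[(3-methylbut-2-enoyl)oxy]cyclohex-4-en-1-yl]-6-methylhepta-1,5-dien-3-yl (2Z)-2-methylbut-2-enoate (C1-OH cis to side chain, trans to senecioate) | C=C([C@H](CC=C(C)C)OC(=O)/C(C)=C\C)[C@@H]1CC=C(C)[C@H](O)[C@H]1OC(=O)C=C(C)C | intermediate
13 | (3S)-2-[(1S,3S,4S,5R,6R)-5-hydroxy-6-methyl-4-[(3-methylbut-2-enoyl)oxy]-7-oxabicyclo[4.1.0]heptan-3-yl]-6-methylhepta-1,5-dien-3-yl (2Z)-2-methylbut-2-enoate (oxirane O, C1-OH and side chain on one face) | C=C([C@H](CC=C(C)C)OC(=O)/C(C)=C\C)[C@@H]1C[C@@H]2O[C@]2(C)[C@H](O)[C@H]1OC(=O)C=C(C)C | intermediate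
14 | CNP0333561.1, (3S)-6-methyl-2-[(1S,3S,4S,6S)-6-methyl-4-[(3-methylbut-2-enoyl)oxy]-5-oxo-7-oxabicyclo[4.1.0]heptan-3-yl]hepta-1,5-dien-3-yl (2Z)-2-methylbut-2-enoate | C=C([C@H](CC=C(C)C)OC(=O)/C(C)=C\C)[C@@H]1C[C@@H]2O[C@]2(C)C(=O)[C@H]1OC(=O)C=C(C)C | target

**Step count and risks**
Total step count: 9. Longest linear sequence: 9 (fully linear from 1).

Steps most likely to fail:

Step 1 (allylic oxidation). Yields of SeO2 oxidations of isopropenyl groups are modest, and ene reaction at the ring C5–H or over-oxidation can compete. The fallback sets out from 1 and comes back at 3. Carvone 1 is chlorinated at the isopropenyl methyl by the ene-type reaction with HOCl (Ca(OCl)2, solid CO2, CH2Cl2–H2O, 0 °C) to give 10-chlorocarvone F1. F1 is then converted into enal 3 by Kornblum oxidation (NaI cat., NaHCO3, DMSO, 60 °C).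

Step 5 (enolate hydroxylation). The sodium enolate could attack the angelate intramolecularly or add to the sulfonimine by-product, and the trans:cis ratio at C6 may be moderate. The fallback sets out from 7 and comes back at 10. Soft enolisation (Me3SiOTf, Et3N, CH2Cl2, −20 °C) avoids a free metal enolate and gives the trimethylsilyl dienol ether F2. Rubottom oxidation of F2 (mCPBA 1.0 equiv, NaHCO3, CH2Cl2, −40 °C) occurs at the far more electron-rich silyl enol ether, anti to the side chain, and after silyl migration gives the 6-(trimethylsilyloxy) enone F3. Mild acid (citric acid, MeOH, 0 °C) cleaves F3 to 10.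

Step 8 (directed epoxidation). The equatorial allylic alcohol flanked by an ester may be slow to epoxidise and may instead be oxidised back to enone 11. Acyl migration from the C6 oxygen to the C1 oxygen in 12 would also misplace the ketone. The fallback sets out from 7 and comes back at 14; it makes the oxirane before the C6 oxygen is introduced. Luche reduction of 7 (NaBH4, CeCl3·7H2O, MeOH, −78 °C), directly analogous to carvone giving cis-carveol, gives the cis-allylic alcohol F4. VO(acac)2/t-BuOOH gives the all-cis epoxy alcohol F5, and Dess–Martin periodinane gives the cis-epoxy ketone F6. NaN(SiMe3)2 in THF at −78 °C forms the sodium enolate F7, the Davis oxaziridine hydroxylates it anti to the side chain to give the sodium alkoxide F8, and NH4Cl quench gives the hydroxy epoxy ketone F9. F9 is acylated with 3-methylbut-2-enoyl chloride and pyridine to give 14. This order also removes the need for a Luche reduction next to an acyloxy group.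

**Further compounds**
F1 | step 1 | (5R)-5-(3-chloroprop-1-en-2-yl)-2-methylcyclohex-2-en-1-one (10-chlorocarvone) | C=C(CCl)[C@@H]1CC=C(C)C(=O)C1
F2 | step 5 | trimethylsilyl dienol ether of 7, (3S)-6-methyl-2-[(1R)-4-methyl-5-(trimethylsilyloxy)cyclohexa-3,5-dien-1-yl]hepta-1,5-dien-3-yl (2Z)-2-methylbut-2-enoate | C=C([C@H](CC=C(C)C)OC(=O)/C(C)=C\C)[C@@H]1CC=C(C)C(O[Si](C)(C)C)=C1
F3 | step 5 | trimethylsilyl ether of 10 (C6-OSiMe3 trans to the side chain) | C=C([C@H](CC=C(C)C)OC(=O)/C(C)=C\C)[C@@H]1CC=C(C)C(=O)[C@H]1O[Si](C)(C)C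
F4 | step 8 | (3S)-2-[(1R,5R)-5-hydroxy-4-methylcyclohex-3-en-1-yl]-6-methylhepta-1,5-dien-3-yl (2Z)-2-methylbut-2-enoate (cis-carveol-type alcohol) | C=C([C@H](CC=C(C)C)OC(=O)/C(C)=C\C)[C@@H]1CC=C(C)[C@H](O)C1
F5 | step 8 | cis-epoxy alcohol from F4 (oxirane O, C1-OH and side chain on one face; C6 unsubstituted) | C=C([C@H](CC=C(C)C)OC(=O)/C(C)=C\C)[C@@H]1C[C@@H]2O[C@]2(C)[C@H](O)C1
F6 | step 8 | cis-epoxy ketone, (3S)-6-methyl-2-[(1S,3R,6S)-6-methyl-5-oxo-7-oxabicyclo[4.1.0]heptan-3-yl]hepta-1,5-dien-3-yl (2Z)-2-methylbut-2-enoate | C=C([C@H](CC=C(C)C)OC(=O)/C(C)=C\C)[C@@H]1C[C@@H]2O[C@]2(C)C(=O)C1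
F7 | step 8 | sodium enolate of F6 (C1–O⁻, C1=C6) | C=C([C@H](CC=C(C)C)OC(=O)/C(C)=C\C)[C@@H]1C[C@@H]2O[C@]2(C)C([O-])=C1.[Na+]
F8 | step 8 | sodium alkoxide of F9 | C=C([C@H](CC=C(C)C)OC(=O)/C(C)=C\C)[C@@H]1C[C@@H]2O[C@]2(C)C(=O)[C@H]1[O-].[Na+]
F9 | step 8 | 6-hydroxy cis-epoxy ketone (des-senecioyl 14; C6-OH trans to side chain and to oxirane O) | C=C([C@H](CC=C(C)C)OC(=O)/C(C)=C\C)[C@@H]1C[C@@H]2O[C@]2(C)C(=O)[C@H]1O
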